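Each molecule of target made from protonated nucleophile sets free two acid, one in freeing the nucleophile and one in step 1, and we reckon the whole flask by where that acid goes.

    electrophile + nucleophile → acid set free + target (k1 = 0.57 M⁻¹ s⁻¹)
    nucleophile + acid set free ⇌ protonated nucleophile, settled at all times (K2 = 5000 M⁻¹)
    acid set free + free base ⇌ salt of the base, settled at all times (K3 = 8800 M⁻¹)
    acid set free → by-product carried off (k4 = 0.031 s⁻¹)
    target ⇌ isomer of the product (K5 = 3.2, k5 = 0.0075 s⁻¹)
    solid base ⇌ free base, rate k6*(cs6 - [free base]) while solid is left; crystals form when [free base] > cs6 (cs6 = 0.56 M, k6 = 0.030 s⁻¹)

| flask | electrophile | protonated nucleophile | solid base | time |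
|---|---|---|---|---|
| north-west | 0.94 M | 1.10 M | 0.940 M | 15 min |
| north-east | 0.94 M | 1.70 M | 0.940 M | 15 min |

* part of the electrophile that has reacted at the end, north-west
* part of the electrophile that has reacted at the end, north-east
* what raising the concentration of protonated nucleophile from its lowest to its highest value here does to the part of the electrophile that has reacted (changes below 5 percentage points count as none) (it falls / it rises / no change)

- as a solid, counted per litre of solution: solid base
- at the start none of the solid base is in solution
- run time (north-west): 15 min

One equivalent of solid base per electrophile is the symmetric case, and it pays for this part of the bill:

base share = solid base / (two × electrophile) = 50.0%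

This is the fraction of the electrophile charge that solid base can pay for at two acid each.

Taking free base as small beside its solubility, the reacted fraction starts with slope 0.536 min⁻¹ and reaches a knee at the base share after 0.933 min. Beyond the knee the acid must leave by step 4. We take the small stock of acid set free as steady in this tail, made at two per electrophile as fast as step 4 carries it off, so that the rate constants of steps 1 and 4 and the balance constant of step 2 enter our reckoning together. With the balance of step 2, the fraction a still unreacted and the excess d of protonated nucleophile over electrophile obey:

da/dt = −g·√(a(a+d)), with g = 0.0798 min⁻¹

a = d·sinh(w)·sinh(w), with w = asinh√(50.0%/d) − g·T/2 and T = 14.1 min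

north-west: d = 17.0%, w = 0.747, reacted 88.6%

north-east: d = 80.9%, w = 0.161, reacted 97.9%

Both curves head for the whole charge, since each flask holds more protonated nucleophile than electrophile, and our rise of 9.3 percentage points exceeds the margin.

The forecast gives 89% and 97%, the second just under ours, and says it rises: “More protonated nucleophile leaves more nucleophile in the buffer and raises the free acid level, which speeds that loss”.

The simulation gives 88.5% for north-west and 97.6% for north-east, a change of 9.1 points: it rises. In north-west at 0.469 min, nucleophile has a half-life of 1.7 s by step 1 and acid set free one of 0.37 min by carry-off. The 38 points reacted there beyond the base share come at two acid each to 0.725 M, and by-product carried off stands at 0.720 M at 15.0 min. In the neighbour flask with 0.23 M of electrophile the base share is 204%, above the whole charge, so we expect no tail; that flask reacts 100%, with 0.0144 M of by-product carried off.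

The constants used here are those of an exercise; no experiment stands behind them.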